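(The constants were set for the occasion; the run is a simulation.)

Ochre and amber, I told myself, carry the same charges and differ in one thing: ochre has its coupling partner from the start, while amber receives it over 15 h.

the same everywhere: free catalyst 50 µM; time 20 h
- amber: substrate 10 mM; coupling partner 9.00 mM (fed, over 15 h); all else is in the flask from the start; the feed brings no volume worth counting
- ochre: substrate 10 mM; coupling partner 9.00 mM; everything together at the start
- green: substrate 10 mM (fed, over 15 h); coupling partner 9.00 mM; all else is in the flask from the start; the feed brings no volume worth counting

    substrate + free catalyst → catalyst intermediate A (k1 = 21000 M⁻¹ h⁻¹)
    coupling partner + catalyst intermediate A → catalyst intermediate B (k2 = 38000 M⁻¹ h⁻¹)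
    catalyst intermediate B ⇌ catalyst intermediate C (K3 = 9.4, k3 = 27 h⁻¹)
    catalyst intermediate C → free catalyst + target (k4 = 1200 h⁻¹)
    2 substrate → self-condensation product (k5 = 0.0088 M⁻¹ h⁻¹)
    coupling partner + target ⇌ idle adduct, settled at all times (K6 = 2000 M⁻¹)

- a species is counted by the substrate in it: one self-condensation product counts as two
- amounts and yields of target count idle adduct too
- a doubled species enters its step squared and goes two at a time
- run time (amber): 20 h

- which flask leads in amount of target, in percent of the substrate charged ("all alike" within 1.5 percentage points) (amber / ochre / green / all alike)
- how much target is there at the end, in percent of the substrate charged: amber
- how much target is there at the end, in percent of the substrate charged: ochre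
- how much target is there at the end, in percent of the substrate charged: green

I reckoned in lifetimes. I assumed the catalyst waits as catalyst intermediate A, its resting state, so that free coupling partner has a pseudo-first-order lifetime of 0.526 h. But the adduct balance keeps a growing share of the unused coupling partner bound, so the whole pool lasts longer. With target near the partner charge, it lasts 10.0 h, far longer than the bare lifetime. That bare lifetime, multiplied by one plus the adduct constant times the partner charge, is my capture lifetime, τ.

In ochre the stretch builds up as target forms, and integrating it gives the early, quicker part of the run a worth of 0.947 of an extra lifetime. So I reckoned 0.472 mM of coupling partner left in ochre, free and bound together, hence target at 85.3 %.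

In amber the feed runs against the stretched lifetime, and I balanced feed rate against loss to get a pool of 3.68 mM when the feed stops. Amber then has half a capture lifetime left. Counting that time at the full τ, the longest lifetime in this reckoning, gave an estimated floor for amber, 67.7 %. My reckoning went no further, and I did not reckon green.

The forecast named ochre as leader, with 74 % for amber, 83 % for ochre and 78.5 % for green, on the ground that “the real brake is the adduct”. My ochre figure stood above its number, and my amber figure was an estimated floor, not its number.

The simulation gave 74.3 % for amber, 83.1 % for ochre and 78.3 % for green, so ochre led and the forecast held.

The gap between ochre and amber was 8.9 percentage points, and with the idle adduct taken out it shrank to 0.0085 points, the largest single effect on that gap. The 5.00 h after amber's feed are 9.50 bare lifetimes but half a capture lifetime. In the neighbour, amber with 0.085 mM of free catalyst, τ falls to 5.88 h, the reckoned pool at the feed's end to 2.57 mM, and the estimated floor rises to 79.0 %. The computed neighbour reached 81.8 %.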